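**Retrosynthetic overview**
1. Target 17 ⇐ cis-2-methyl ketone 15 by Wittig bromomethylenation and acidic release of the phenol; 15 ⇐ cyclopentene 12 by hydroboration/oxidation.
2. Key disconnection: the aryl–C(quaternary) bond of 12, made by copper-catalysed anti-SN2' coupling of aryl Grignard 11 (from iodide 4) with the enantioenriched allylic picolinate 10 (1,3-chirality transfer).
3. Fragment A (4): m-cresol → para-bromination → ortho-iodination → MOM ether. Fragment B (10): 3-methylcyclopent-2-en-1-one → α-methylation → CBS reduction → picolinate.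
4. Rings: the arene and the cyclopentane both come ready-made from the two starting materials; no ring is formed in the route.

Assumption: in the "Why" lines the cyclopentane carbons of the target are called C1 (quaternary), C2 (CHCH3) and C3 (C=CHBr); the (S)-CBS catalyst is taken to give the (R)-alcohol by the usual model.

**Step 1**
Reactants: 1 m-cresol
Product: 2 4-bromo-3-methylphenol
Conditions: Br2 (1.0 equiv), CH2Cl2, −10 → 0 °C; recrystallisation
Reagents that add atoms: bromine, BrBr
Why: Electrophilic aromatic bromination goes para to OH (ortho to the methyl group), and the minor ortho isomer is removed by crystallisation.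

**Step 2**
Reactants: 2 4-bromo-3-methylphenol
Product: 3 4-bromo-2-iodo-5-methylphenol
Conditions: NIS (1.05 equiv), TsOH·H2O (10 mol %), MeCN, 0 °C → rt
Reagents that add atoms: N-iodosuccinimide, O=C1CCC(=O)N1I
Why: Electrophilic aromatic iodination with the para position blocked goes to the open ortho carbon para to the methyl group rather than the flanked one between OH and CH3.

**Step 3**
Reactants: 3 4-bromo-2-iodo-5-methylphenol
Product: 4 1-bromo-5-iodo-4-(methoxymethoxy)-2-methylbenzene
Conditions: MOMCl, i-Pr2NEt, CH2Cl2, 0 °C → rt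
Reagents that add atoms: chloromethyl methyl ether, COCCl
Why: O-alkylation of the phenol gives a MOM acetal that survives Grignard, borane and ylide chemistry and falls off in mild acid.

**Step 4**
Reactants: 5 3-methylcyclopent-2-en-1-one
Product: 8 2,3-dimethylcyclopent-2-en-1-one, via potassium dienolate 6 (not isolated), via deconjugated enone 7 (not isolated)
Conditions: KOt-Bu (1.1 equiv), t-BuOH/THF, 0 °C; MeI (1.0 equiv, slow addition), 0 °C → rt; aq. NH4Cl; distillation
Reagents that add atoms: methyl iodide, CI
Why: Extended-enolate (deconjugative) α-alkylation: the thermodynamic dienolate is methylated at C2 and the β,γ-enone re-conjugates to the tetrasubstituted enone, with limiting MeI holding back the 2,2-dimethyl by-product (modest yield, recovered 5 is recycled).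

**Step 5**
Reactants: 8 2,3-dimethylcyclopent-2-en-1-one
Product: 9 (1R)-2,3-dimethylcyclopent-2-en-1-ol
Conditions: (S)-Me-CBS (10 mol %), BH3·SMe2 (0.6 equiv), THF, −20 °C; MeOH quench
Reagents that add atoms: none
Why: Corey–Bakshi–Shibata reduction, in which the tetrasubstituted alkenyl carbon acts as the large group and the CH2 as the small one, so the (S)-catalyst delivers hydride to give the (R)-allylic alcohol.

**Step 6**
Reactants: 9 (1R)-2,3-dimethylcyclopent-2-en-1-ol
Product: 10 (1R)-2,3-dimethylcyclopent-2-en-1-yl pyridine-2-carboxylate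
Conditions: picolinic acid (1.2 equiv), DCC (1.2 equiv), DMAP (10 mol %), CH2Cl2, 0 °C → rt
Reagents that add atoms: picolinic acid, OC(=O)c1ccccn1
Why: Steglich esterification leaves the C–O bond and thus the (R) centre untouched and installs a chelating leaving group for the coupling (used promptly, kept cold).

**Step 7**
Reactants: 4 1-bromo-5-iodo-4-(methoxymethoxy)-2-methylbenzene; 10 (1R)-2,3-dimethylcyclopent-2-en-1-yl pyridine-2-carboxylate
Product: 12 1-bromo-5-[(1R)-1,2-dimethylcyclopent-2-en-1-yl]-4-(methoxymethoxy)-2-methylbenzene, via aryl Grignard reagent 11 (not isolated)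
Conditions: 4 (1.6 equiv), i-PrMgCl·LiCl (1.55 equiv), THF, −20 °C, 1 h; then Cu(acac)2 (20 mol %), 10 (1.0 equiv), THF, −20 → 0 °C
Reagents that add atoms: none
Why: Iodine–magnesium exchange is selective for the iodide over the bromide, and copper-catalysed allylic substitution of the magnesium-chelated picolinate then goes anti-SN2', the aryl group entering the methyl-bearing γ-carbon on the face opposite the leaving group so that the (R) carbinol centre is relayed into the (R) quaternary centre.

**Step 8**
Reactants: 12 1-bromo-5-[(1R)-1,2-dimethylcyclopent-2-en-1-yl]-4-(methoxymethoxy)-2-methylbenzene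
Product: 15 (2R,3R)-3-[5-bromo-2-(methoxymethoxy)-4-methylphenyl]-2,3-dimethylcyclopentan-1-one, via alkylborane 13 (not isolated), via cyclopentanol 14 (not isolated)
Conditions: BH3·THF (2 equiv), THF, 0 °C → rt; then NMO (6 equiv), 4 Å MS, CH2Cl2; n-Pr4N[RuO4] (5 mol %), rt
Reagents that add atoms: N-methylmorpholine N-oxide, C[N+]1([O-])CCOCC1
Why: Syn, anti-Markovnikov hydroboration on the face away from the bulky aryl group puts the new C2–H trans to aryl (C2-methyl cis to aryl), and amine-oxide oxidation of C–B followed by Ley–Griffith oxidation gives the ketone under neutral conditions that do not epimerise C2.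

**Step 9**
Reactants: 15 (2R,3R)-3-[5-bromo-2-(methoxymethoxy)-4-methylphenyl]-2,3-dimethylcyclopentan-1-one
Product: 17 4-bromo-2-[(1R,2R,3E)-3-(bromomethylidene)-1,2-dimethylcyclopentyl]-5-methylphenol, via MOM-protected bromoalkene 16 (not isolated)
Conditions: Ph3P+CH2Br Br− (3.0 equiv), NaN(SiMe3)2 (2.9 equiv), THF, −78 °C; 15, −78 → 0 °C; then MeOH, 3 M HCl, 45 °C; chromatography
Reagents that add atoms: (bromomethyl)triphenylphosphonium bromide, BrC[P+](c1ccccc1)(c1ccccc1)c1ccccc1.[Br-]
Why: Wittig bromomethylenation places bromine on the less hindered CH2 side of the ketone (E, anti to C2), the cold base-free ylide limiting enolisation at C2, and acid-catalysed transacetalisation in the same flask then frees the phenol.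

**Compound list**
1 | m-cresol (3-methylphenol) | Cc1cccc(O)c1 | starting material
2 | 4-bromo-3-methylphenol | Cc1cc(O)ccc1Br | intermediate
3 | 4-bromo-2-iodo-5-methylphenol | Cc1cc(O)c(I)cc1Br | intermediate
4 | 1-bromo-5-iodo-4-(methoxymethoxy)-2-methylbenzene | COCOc1cc(C)c(Br)cc1I | intermediate
5 | 3-methylcyclopent-2-en-1-one | CC1=CC(=O)CC1 | starting material
6 | potassium 3-methylcyclopenta-1,3-dien-1-olate | [O-]C1=CC(C)=CC1.[K+] | intermediate (not isolated)
7 | 2,3-dimethylcyclopent-3-en-1-one (racemic) | CC1C(=O)CC=C1C | intermediate (not isolated)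
8 | 2,3-dimethylcyclopent-2-en-1-one | CC1=C(C)C(=O)CC1 | intermediate
9 | (1R)-2,3-dimethylcyclopent-2-en-1-ol | CC1=C(C)[C@H](O)CC1 | intermediate
10 | (1R)-2,3-dimethylcyclopent-2-en-1-yl pyridine-2-carboxylate | CC1=C(C)[C@H](OC(=O)c2ccccn2)CC1 | intermediate
11 | [5-bromo-2-(methoxymethoxy)-4-methylphenyl]magnesium chloride (LiCl complex) | COCOc1cc(C)c(Br)cc1[Mg]Cl | intermediate (not isolated)
12 | 1-bromo-5-[(1R)-1,2-dimethylcyclopent-2-en-1-yl]-4-(methoxymethoxy)-2-methylbenzene | COCOc1cc(C)c(Br)cc1[C@]1(C)CCC=C1C | intermediate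
13 | {(1R,2S,3R)-3-[5-bromo-2-(methoxymethoxy)-4-methylphenyl]-2,3-dimethylcyclopentyl}borane (B and the new C2–H cis, both trans to aryl) | COCOc1cc(C)c(Br)cc1[C@]1(C)CC[C@@H](B)[C@@H]1C | intermediate (not isolated)
14 | (1R,2R,3R)-3-[5-bromo-2-(methoxymethoxy)-4-methylphenyl]-2,3-dimethylcyclopentan-1-ol (OH trans to aryl, 2-methyl cis to aryl; present as its borate) | COCOc1cc(C)c(Br)cc1[C@]1(C)CC[C@@H](O)[C@@H]1C | intermediate (not isolated)
15 | (2R,3R)-3-[5-bromo-2-(methoxymethoxy)-4-methylphenyl]-2,3-dimethylcyclopentan-1-one | COCOc1cc(C)c(Br)cc1[C@]1(C)CCC(=O)[C@@H]1C | intermediate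
16 | 1-bromo-5-[(1R,2R,3E)-3-(bromomethylidene)-1,2-dimethylcyclopentyl]-4-(methoxymethoxy)-2-methylbenzene | COCOc1cc(C)c(Br)cc1[C@]1(C)CC/C(=C\Br)[C@@H]1C | intermediate (not isolated)
17 | 4-bromo-2-[(1R,2R,3E)-3-(bromomethylidene)-1,2-dimethylcyclopentyl]-5-methylphenol | Cc1cc(O)c([C@]2(C)CC/C(=C\Br)[C@@H]2C)cc1Br | target

**Totals**
Total step count: 9. Longest linear sequence: 6 steps (steps 1–3 or steps 4–6, then steps 7–9).

**Steps most likely to fail, with fallbacks**

Step 7 is the most exposed step. The γ-carbon is fully substituted, the alkene is tetrasubstituted and the aryl nucleophile carries an ortho substituent, so α-attack, elimination to the diene or attack at the ester carbonyl may win. The fallback sets out from alcohol 9 and phenol 2 and comes back at 12. Mitsunobu etherification of 2 with 9 (PPh3, DIAD, toluene, 0 °C) goes with inversion to the aryl ether 1-bromo-4-{[(1S)-2,3-dimethylcyclopent-2-en-1-yl]oxy}-2-methylbenzene F1. Heating F1 (N,N-diethylaniline, 170 °C) brings about a suprafacial aromatic Claisen rearrangement to the free ortho carbon para to the methyl group and gives 4-bromo-2-[(1R)-1,2-dimethylcyclopent-2-en-1-yl]-5-methylphenol F2. Inversion followed by suprafacial transfer gives the same (R) quaternary centre as the anti-SN2' reaction. MOMCl and i-Pr2NEt then convert F2 into 12.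

Step 9 is the second risk. The basic ylide can enolise the ketone and epimerise C2 to the more stable trans isomer, the ketone is hindered, and some Z isomer is likely. The fallback sets out from 15 and comes back at 16. A boron-Wittig reaction (CH2(Bpin)2 and lithium 2,2,6,6-tetramethylpiperidide, THF, 0 → −78 °C, then 15) gives the alkenyl boronate 2-{(E)-[(2S,3R)-3-[5-bromo-2-(methoxymethoxy)-4-methylphenyl]-2,3-dimethylcyclopentylidene]methyl}-4,4,5,5-tetramethyl-1,3,2-dioxaborolane F3, with boron on the CH2 side. F3 can be freed of its Z isomer by chromatography. Bromodeboronation with retention (CuBr2, MeOH/H2O, 70 °C) then gives 16, which goes into the acid treatment of step 9.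

Step 8 is the third risk, because the C2 configuration rests on borane adding to the face away from the aryl group. If addition takes place on the aryl face instead, the C2 epimer of 15 would result. The fallback sets out from 12 and comes back at 15, and it turns that same facial preference around. Epoxidation (mCPBA, NaHCO3, CH2Cl2, 0 °C) gives the epoxide (2S)-2-[5-bromo-2-(methoxymethoxy)-4-methylphenyl]-1,2-dimethyl-6-oxabicyclo[3.1.0]hexane with oxygen cis to aryl F4. Meinwald rearrangement (BF3·OEt2, CH2Cl2, −78 °C) opens the tertiary C–O bond and shifts hydride from C3 to C2 anti to the departing oxygen, which again places the C2-methyl cis to aryl and gives 15.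

**Further compounds**
F1 | step 7 | 1-bromo-4-{[(1S)-2,3-dimethylcyclopent-2-en-1-yl]oxy}-2-methylbenzene | CC1=C(C)[C@@H](Oc2ccc(Br)c(C)c2)CC1
F2 | step 7 | 4-bromo-2-[(1R)-1,2-dimethylcyclopent-2-en-1-yl]-5-methylphenol | Cc1cc(O)c([C@]2(C)CCC=C2C)cc1Br
F3 | step 9 | 2-{(E)-[(2S,3R)-3-[5-bromo-2-(methoxymethoxy)-4-methylphenyl]-2,3-dimethylcyclopentylidene]methyl}-4,4,5,5-tetramethyl-1,3,2-dioxaborolane | COCOc1cc(C)c(Br)cc1[C@]1(C)CC/C(=C\B2OC(C)(C)C(C)(C)O2)[C@@H]1C
F4 | step 8 | (2S)-2-[5-bromo-2-(methoxymethoxy)-4-methylphenyl]-1,2-dimethyl-6-oxabicyclo[3.1.0]hexane, epoxide oxygen cis to aryl | COCOc1cc(C)c(Br)cc1[C@]1(C)CC[C@@H]2O[C@]12C
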